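The constants point to a fast catalytic round inside a slower loss of catalyst.

    precatalyst ⇌ free catalyst (K1 = 0.96, k1 = 0.989 /h)
    free catalyst → spent catalyst B (k2 = 0.420 /h)
    starting material + free catalyst → catalyst intermediate (k3 = 1750 /M/h)
    free catalyst → spent catalyst A (k4 = 2.95 × 10⁻⁴ /h)
    catalyst intermediate → free catalyst + target (k5 = 541 /h)

common to all: starting material 20 mM; time 8.0 h
- east: precatalyst 0.83 mM
- south-east: precatalyst 0.64 mM

- which of these there is most of at the end, counted by the starting material in it, east (catalyst intermediate / target / starting material)
- which of these there is most of at the end, counted by the starting material in it, south-east (catalyst intermediate / target / starting material)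
- amount of the one of these that there is most of at the end, in percent of the starting material charged, east
- amount of the one of these that there is most of at the end, in percent of the starting material charged, south-east

Starting material A falls by capture on free catalyst C with constant κ = 1750 /M/h, a pseudo-first-order decay whose rate follows C, so the logarithm of charged over remaining A equals κ times the time integral of C. Catalyst intermediate returns C at 541 /h, faster than C is captured at full charge, 35.0 /h. C dies at 0.420 /h, the other exit being slower.

A first guess holds precatalyst and C at equilibrium, K = 0.96, because the pair relaxes with half-life 0.343 h, shorter than the death half-life, 1.65 h. C then has share 0.490 of the pair, which decays at λ = 0.206 /h.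

But a decaying pair is not at equilibrium: with forward constant f = 0.989 /h, the ratio of C to precatalyst must be K times (one minus λ/f), which is 0.760. Putting this back gives λ = 0.181 /h, the ratio becomes 0.784, and a further round gives 0.185 /h.

The integral of C per charge is the spent fraction divided by 0.420 /h, which suggests 1.84 h at 8.0 h. Yet the catalyst starts as precatalyst, so death lags. The two rates of the pair multiply to f times the death constant, so the fast rate is μ = 2.25 /h, and its own term has the time constant 0.444 h, shorter than the 8.0 h of the run. The spent fraction is one minus μ/(μ−λ) times exp(−λt), or 0.751.

This gives 1.79 h for θ, the catalyst exposure: the time integral of free catalyst up to the end, per amount of precatalyst charged. Remaining A is exp(−κ·charge·θ), so this reckoning commits to target, at 92.6 % in east and 86.5 % in south-east. One objection stays uncomputed: with the starting material at its full charge, catalyst intermediate stands at 0.0647 of C's amount, and that part is sheltered from death.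

The forecast says target in east at 92.4 % and target in south-east at 86.3 %, holding that “conversion is set by the total catalyst exposure before the free catalyst dies”, with that exposure about 1.8 times the charge in hour units.

The simulation gives target at 92.5 % in east and target at 86.4 % in south-east. In south-east at 8.00 h, catalyst intermediate passes on with half-life 0.077 min, shorter than the 0.15 h in which free catalyst enters it, and it stands at 0.0974 % of the catalyst charged against 11.0 % free. South-east's remaining 14 % reads as an exposure of 1.78 h, and θ on the same flask charged with 0.16 mM of precatalyst leaves 60.6 % of the starting material, where that flask holds 61 %.

The numbers of this flask are those of an exercise; no experiment stands behind them.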